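The data are simulated with made-up constants.

Step 1. I start from the ligand.

the same everywhere: substrate 0.50 M; free catalyst 0.1 mol%

| run | reagent | added ligand | remark | time |
|---|---|---|---|---|
| larch | 1.5 equiv | 0.0031 mM | run made earlier |  |
| ash | 1.5 equiv | 0.30 mM | run made earlier |  |
| alpha | 1.50 equiv | 0.0050 mM |  | 15 h |
| theta | 1.50 equiv | 0.015 mM |  | 15 h |
| zeta | 1.50 equiv | 0.040 mM |  | 15 h |
| beta | 1.50 equiv | 0.12 mM |  | 15 h |
| eta | 1.50 equiv | 0.40 mM |  | 15 h |

| run | time / h | target / % | substrate / % |
|---|---|---|---|
| larch | 2.00 | 5.3 | 91.8 |
| larch | 4.00 | 7.1 | 85.0 |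
| larch | 6.00 | 8.6 | 78.7 |
| larch | 8.00 | 11.7 | 72.5 |
| ash | 1.00 | 1.7 | 99.0 |
| ash | 2.50 | 2.1 | 96.0 |
| ash | 5.00 | 4.4 | 91.3 |
| ash | 8.00 | 5.7 | 87.5 |

(each reading ± 0.5 percentage points)

- the numbers in the tables scatter by 0.5 percentage points (one standard deviation)
- steps that have been proposed: reagent + free catalyst <-> catalyst intermediate A; substrate + catalyst intermediate A -> catalyst intermediate B; catalyst intermediate B -> by-product + catalyst intermediate C; catalyst intermediate C -> free catalyst + target; free catalyst + added ligand <-> idle complex; target <-> isomer of the product
- "hardly changes" means that all values lie within two and a half points (for a concentration: within two and a half percent of the largest)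

- [target] at the end for alpha, theta, zeta, beta, eta, in this order
- how that number moves from the first to the last of them (hardly changes / falls, then rises / falls all the way / rises all the way / rises, then falls)

Step 2. The catalyst charged is 0.500 mM. I assume that added ligand holds free catalyst one to one in the idle complex, an off-cycle form. Ligand equal to catalyst is then the zero of my scale. I define the working share as one minus ligand over catalyst charged, which for eta is 20.0% and for beta 76.0%.

Step 3. Larch and ash have the same charges of substrate, reagent and free catalyst and differ in added ligand. By 8.00 h larch keeps 72.5% of its substrate and ash keeps 87.5%. Their working shares are 99.4% for larch and 40.0% for ash. Read as first-order losses, the readings give ash's rate over larch's as 0.415, and the shares give 0.402. One number comes from readings and the other from the charge, so I keep the assumption. Ash ends behind larch because its working share is smaller.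

Step 4. My own reckoning takes larch's loss per unit of working share, 0.0404 h⁻¹, as a reading. Over 15 h that gives a substrate loss of 45.2% in alpha and 11.4% in eta. So I expect the row to fall from alpha to eta.

Step 5. The forecast gives 0.087 M, 0.086 M, 0.082 M, 0.072 M and 0.023 M, and its shape is falls all the way. Its ground is that “active catalyst is about 0.5 mM minus ligand”.

Step 6. The flasks give 0.0875 M, 0.0863 M, 0.0833 M, 0.0730 M and 0.0282 M, and the shape is falls all the way.

    reagent + free catalyst ⇌ catalyst intermediate A (K = 0.910 M⁻¹, k = 16.0 M⁻¹ min⁻¹)
    substrate + catalyst intermediate A → catalyst intermediate B (k = 4.10 M⁻¹ min⁻¹)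
    catalyst intermediate B → by-product + catalyst intermediate C (k = 13.0 min⁻¹)
    catalyst intermediate C → free catalyst + target (k = 12.0 min⁻¹)
    free catalyst + added ligand ⇌ idle complex, settled at all times (K = 2.50 × 10⁵ M⁻¹)
    target ⇌ isomer of the product (K = 1.70, k = 0.0110 min⁻¹)

In alpha the half-life of target by its forward step to the isomer of the product is 1.1 h at 6.18 h, shorter than the 15 h of the run. At the end the ratio of target to isomer is 0.665 in alpha and 0.687 in eta. The working share of eta was 20.0%, and at 15.0 h the catalyst outside the idle complex is 24.3% of the charge. The working share of beta was 76.0%, and there the catalyst outside the idle complex at 15.0 h is 76.4%.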